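**Plan**
- Retrosynthesis: the benzyl group on the C7 oxygen is removed last. Ring C is cut at O1–C2 (oxidative cyclisation of a 2'-hydroxychalcone), at C2–C3 (Claisen–Schmidt condensation) and at C4–C4a (acylation of an ortho-lithiated aryl ether).
- Ring A is then cut at C4a–C8a, C5–C6 and C8–C8a into a trialkoxycyclobutenone and methoxyacetylene. This works because ring A carries oxygen on five adjacent carbons (C5, C6, C7, C8, C8a) and a carbon substituent only on C4a. C6, C7, C8 and C8a are the four squarate carbons with their oxygens; C5 and C4a are the two carbons of the ynol ether.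
- Forward: dimethyl squarate is reduced, O-methylated and given a benzyloxy group at its β-carbon. Benzannulation with methoxyacetylene closes ring A as a phenol. MOM protection and ortho-lithiation bring in the acetyl group. Chalcone formation and I2/DMSO close ring C. Hydrogenolysis frees the 7-OH.
- Stereochemistry: the target has no stereocentre. The sp3 centres that appear on the way are racemic and are erased, and the E-alkene of the chalcone disappears when ring C forms.

Key step: step 5

Remark: the sp3 centres that arise on the way (in the reduced squarate, the cyclobutenones, the cyclohexadienone and the flavanone) are handled as racemates; each becomes sp2 later, so this has no consequence.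

**Step 1**
Reactants: 1 dimethyl squarate
Product: 2 4-hydroxy-2,3-dimethoxycyclobut-2-en-1-one (racemic)
Conditions: LiAlH(OtBu)3 (1.1 equiv), THF, −78 → −20 °C; cold aq. NaH2PO4/Na2HPO4 buffer (pH 7); used crude
Reagents that add atoms: none
Why: 1,2-hydride reduction of one carbonyl of a dialkyl squarate by the bulky, mild LiAlH(OtBu)3 is the established way to 4-hydroxy-2,3-dialkoxycyclobutenones, the remaining carbonyl being a deactivated vinylogous ester; the new C4 centre forms racemic.

**Step 2**
Reactants: 2 4-hydroxy-2,3-dimethoxycyclobut-2-en-1-one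
Product: 3 2,3,4-trimethoxycyclobut-2-en-1-one (racemic)
Conditions: MeI (10 equiv), Ag2O (1.5 equiv), 4 Å molecular sieves, CH2Cl2, rt, dark
Reagents that add atoms: iodomethane, CI
Why: Purdie methylation (Ag2O/MeI) etherifies the carbinol under nearly neutral conditions, avoiding the acid that would convert 2 into a semisquarate and the strong base that could open the ring; the ether becomes the C8 methoxy group and blocks lactone formation on later heating.

**Step 3**
Reactants: 3 2,3,4-trimethoxycyclobut-2-en-1-one; 4 benzyl alcohol
Product: 5 3-(benzyloxy)-2,4-dimethoxycyclobut-2-en-1-one (racemic)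
Conditions: 4 (5 equiv), NaH (0.1 equiv), THF, 0 °C → rt, 5 Å molecular sieves to take up MeOH
Reagents that add atoms: none
Why: vinylogous transesterification by conjugate addition–elimination, in which benzyloxide adds to the β-carbon C3, the only position whose enolate adduct can expel methoxide, so the C2 and C4 methoxy groups stay and the exchange is driven by excess alcohol and removal of methanol.

**Step 4**
Reactants: 6 chloroacetaldehyde dimethyl acetal
Product: 8 methoxyacetylene, via sodium methoxyacetylide 7 (not isolated)
Conditions: NaNH2 (3 equiv), liquid NH3, −33 °C; cold saturated aq. NaCl; distilled (bp about 23 °C) into a −78 °C trap and kept as a cold toluene solution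
Reagents that add atoms: none
Why: double elimination (loss of HCl and of methanol) with NaNH2 is the classical preparation of alkoxyacetylenes from chloroacetal precursors, the acetylide being protonated on aqueous quench.

**Step 5**
Reactants: 5 3-(benzyloxy)-2,4-dimethoxycyclobut-2-en-1-one; 8 methoxyacetylene
Product: 13 3-(benzyloxy)-2,4,5-trimethoxyphenol, via vinylketene 9 (not isolated), via alkenylcyclobutenone 10 (not isolated), via dienylketene 11 (not isolated), via cyclohexadienone 12 (not isolated)
Conditions: 8 (4 equiv), degassed toluene, sealed tube, 80 °C then 110 °C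
Reagents that add atoms: none
Why: Heating opens 5 by a four-electron electrocyclic ring opening (the C4 methoxy turning outward) to vinylketene 9, whose ketene C=C adds methoxyacetylene in a [2+2] cycloaddition to give 10. A second four-electron opening, again with the methoxy group on the sp3 carbon turning outward so that the alkenyl arm points inward, gives the (Z)-dienylketene 11, and ring A closes by a disrotatory six-electron electrocyclisation (C8–C8a bond) to dienone 12, which tautomerises to phenol 13. The closest known reaction is the Danheiser benzannulation of cyclobutenones with alkoxyacetylenes. No stereocentre is set: the centres of 5, 10 and 12 are racemic and vanish on aromatisation. The step needs regiocontrol in the ketene–alkyne union, and the polarity of the ynol ether secures it: its unsubstituted nucleophilic carbon attacks the ketene carbonyl carbon (C4a–C8a) and its methoxy-bearing carbon bonds to the ketene α-carbon (C5–C6), so that H sits on C4a, OMe on C5, the ketene oxygen becomes the free C8a hydroxyl and the benzyloxy group of the β-carbon ends on C7. Methoxyacetylene has no β-hydrogen and cannot fragment to ketene by a retro-ene path at this temperature, and its low boiling point is met by the sealed vessel and the excess.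

**Step 6**
Reactants: 13 3-(benzyloxy)-2,4,5-trimethoxyphenol
Product: 14 3-(benzyloxy)-1,2,4-trimethoxy-5-(methoxymethoxy)benzene
Conditions: MOMCl, iPr2NEt, CH2Cl2, 0 °C → rt
Reagents that add atoms: chloromethyl methyl ether, COCCl
Why: standard O-alkylation of a phenol to its methoxymethyl ether, which masks the acidic OH and supplies a strong ortho-directing group for the lithiation that follows.

**Step 7**
Reactants: 14 3-(benzyloxy)-1,2,4-trimethoxy-5-(methoxymethoxy)benzene; 15 N-methoxy-N-methylacetamide
Product: 18 1-[4-(benzyloxy)-2-hydroxy-3,5,6-trimethoxyphenyl]ethan-1-one, via aryllithium 16 (not isolated), via MOM-protected ketone 17 (not isolated)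
Conditions: n-BuLi (1.2 equiv), THF, −78 → 0 °C; 15 (1.5 equiv), −78 °C → rt; then 3 M aq. HCl, MeOH, 40 °C
Reagents that add atoms: none
Why: directed ortho-metalation at the only ring C–H, flanked by the OMOM and OMe directors, followed by Weinreb amide acylation (which stops at the ketone) and acid methanolysis of the MOM acetal beside the new carbonyl gives the hydroxy ketone without the Lewis acids of a Friedel–Crafts or Fries acylation, which could cleave the benzyl ether between two methoxy groups or shift it to the free para carbon.

**Step 8**
Reactants: 18 1-[4-(benzyloxy)-2-hydroxy-3,5,6-trimethoxyphenyl]ethan-1-one; 19 4-methoxybenzaldehyde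
Product: 20 (E)-1-[4-(benzyloxy)-2-hydroxy-3,5,6-trimethoxyphenyl]-3-(4-methoxyphenyl)prop-2-en-1-one
Conditions: 19 (1.2 equiv), 50% aq. KOH, EtOH, rt; then aq. HCl
Reagents that add atoms: none
Why: Claisen–Schmidt aldol condensation of the methyl ketone with a non-enolisable aldehyde, well known for fully oxygenated 2'-hydroxyacetophenones, the E-alkene arising from the elimination under thermodynamic control.

**Step 9**
Reactants: 20 (E)-1-[4-(benzyloxy)-2-hydroxy-3,5,6-trimethoxyphenyl]-3-(4-methoxyphenyl)prop-2-en-1-one
Product: 22 7-(benzyloxy)-5,6,8-trimethoxy-2-(4-methoxyphenyl)-4H-chromen-4-one, via flavanone 21 (not isolated)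
Conditions: I2 (0.1 equiv), DMSO, 130 °C
Reagents that add atoms: none
Why: iodine–DMSO oxidative cyclisation, in which the phenol closes ring C by 6-endo-trig oxa-Michael addition and iodination at C3 with loss of HI gives the chromone while DMSO reoxidises HI to I2, a sequence routine for benzyloxy- and polymethoxy-chalcones.

**Step 10**
Reactants: 22 7-(benzyloxy)-5,6,8-trimethoxy-2-(4-methoxyphenyl)-4H-chromen-4-one
Product: 23 7-hydroxy-5,6,8-trimethoxy-2-(4-methoxyphenyl)-4H-chromen-4-one (target)
Conditions: H2 (1 atm), 10% Pd/C, EtOAc–MeOH, rt, stopped after one equivalent of H2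
Reagents that add atoms: none
Why: catalytic hydrogenolysis cleaves the benzyl aryl ether and leaves the four methyl ethers, including the Lewis-acid-sensitive C5 methoxy, untouched, the chromone C2=C3 bond being reduced far more slowly.

**Compound list**
1 | dimethyl squarate (3,4-dimethoxycyclobut-3-ene-1,2-dione) | COC1=C(OC)C(=O)C1=O | starting material
2 | 4-hydroxy-2,3-dimethoxycyclobut-2-en-1-one (racemic) | COC1=C(OC)C(O)C1=O | intermediate
3 | 2,3,4-trimethoxycyclobut-2-en-1-one (racemic) | COC1=C(OC)C(OC)C1=O | intermediate
4 | benzyl alcohol | OCc1ccccc1 | starting material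
5 | 3-(benzyloxy)-2,4-dimethoxycyclobut-2-en-1-one (racemic) | COC1C(OCc2ccccc2)=C(OC)C1=O | intermediate
6 | chloroacetaldehyde dimethyl acetal (2-chloro-1,1-dimethoxyethane) | COC(CCl)OC | starting material
7 | sodium methoxyacetylide | COC#[C-].[Na+] | intermediate
8 | methoxyacetylene (methoxyethyne) | COC#C | intermediate
9 | (Z)-3-(benzyloxy)-2,4-dimethoxybuta-1,3-dien-1-one (vinylketene) | O=C=C(OC)/C(OCc1ccccc1)=C/OC | intermediate
10 | 4-[(Z)-1-(benzyloxy)-2-methoxyethenyl]-3,4-dimethoxycyclobut-2-en-1-one (racemic) | O=C1C=C(OC)C1(OC)/C(OCc2ccccc2)=C/OC | intermediate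
11 | (3Z,5Z)-5-(benzyloxy)-3,4,6-trimethoxyhexa-1,3,5-trien-1-one (dienylketene) | O=C=C/C(OC)=C(OC)\C(OCc1ccccc1)=C\OC | intermediate
12 | 5-(benzyloxy)-3,4,6-trimethoxycyclohexa-2,4-dien-1-one (racemic) | O=C1C=C(OC)C(OC)=C(OCc2ccccc2)C1OC | intermediate
13 | 3-(benzyloxy)-2,4,5-trimethoxyphenol | Oc1cc(OC)c(OC)c(OCc2ccccc2)c1OC | intermediate
14 | 3-(benzyloxy)-1,2,4-trimethoxy-5-(methoxymethoxy)benzene | COCOc1cc(OC)c(OC)c(OCc2ccccc2)c1OC | intermediate
15 | N-methoxy-N-methylacetamide | CC(=O)N(C)OC | starting material
16 | [4-(benzyloxy)-3,5,6-trimethoxy-2-(methoxymethoxy)phenyl]lithium | [Li]c1c(OCOC)c(OC)c(OCc2ccccc2)c(OC)c1OC | intermediate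
17 | 1-[4-(benzyloxy)-3,5,6-trimethoxy-2-(methoxymethoxy)phenyl]ethan-1-one | CC(=O)c1c(OCOC)c(OC)c(OCc2ccccc2)c(OC)c1OC | intermediate
18 | 1-[4-(benzyloxy)-2-hydroxy-3,5,6-trimethoxyphenyl]ethan-1-one | CC(=O)c1c(O)c(OC)c(OCc2ccccc2)c(OC)c1OC | intermediate
19 | 4-methoxybenzaldehyde | COc1ccc(C=O)cc1 | starting material
20 | (E)-1-[4-(benzyloxy)-2-hydroxy-3,5,6-trimethoxyphenyl]-3-(4-methoxyphenyl)prop-2-en-1-one | COc1ccc(/C=C/C(=O)c2c(O)c(OC)c(OCc3ccccc3)c(OC)c2OC)cc1 | intermediate
21 | 7-(benzyloxy)-5,6,8-trimethoxy-2-(4-methoxyphenyl)chroman-4-one (racemic) | COc1ccc(C2CC(=O)c3c(OC)c(OC)c(OCc4ccccc4)c(OC)c3O2)cc1 | intermediate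
22 | 7-(benzyloxy)-5,6,8-trimethoxy-2-(4-methoxyphenyl)-4H-chromen-4-one | COc1ccc(-c2cc(=O)c3c(OC)c(OC)c(OCc4ccccc4)c(OC)c3o2)cc1 | intermediate
23 | 7-hydroxy-5,6,8-trimethoxy-2-(4-methoxyphenyl)-4H-chromen-4-one (7-hydroxy-4',5,6,8-tetramethoxyflavone) | COc1ccc(-c2cc(=O)c3c(OC)c(OC)c(O)c(OC)c3o2)cc1 | target

**Step count**
Total: 10 steps. Longest linear sequence: 9 steps (1, 2, 3, 5, 6, 7, 8, 9, 10); step 4 is a one-step side branch that supplies 8.

**Steps most likely to fail**

Step 5. The trialkoxy vinylketene is electron-rich and may dimerise, oligomerise or be captured by the product phenol before the volatile ynol ether intercepts it, and the [2+2] union itself may be slow. The fallback makes the ring closure intramolecular through a Moore-type ring expansion and sets out from dimethyl squarate 1. Methyl vinyl ether is lithiated with t-BuLi in THF at −78 → 0 °C to 1-methoxyvinyllithium F1. Addition of F1 to one carbonyl of 1 at −78 °C, followed by a quench with saturated aq. NH4Cl, gives 4-hydroxy-2,3-dimethoxy-4-(1-methoxyethenyl)cyclobut-2-en-1-one F2. Methylation of F2 with MeI/Ag2O gives 2,3,4-trimethoxy-4-(1-methoxyethenyl)cyclobut-2-en-1-one F3. Exchange of the C3 methoxy group of F3 with benzyl alcohol 4, as in step 3, gives 3-(benzyloxy)-2,4-dimethoxy-4-(1-methoxyethenyl)cyclobut-2-en-1-one F4. Heating F4 in toluene at 110 °C should open the ring with the methoxy group outward and close the dienylketene onto the methoxyvinyl terminus, and tautomerisation then gives phenol 13, where the route is rejoined.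

Step 3. The alkoxy exchange is close to thermoneutral and may stall at equilibrium, and alkoxide may instead attack the carbonyl and open the strained ring. The fallback sets out from 3 and makes the displacement irreversible. Hydrolysis with LiOH (1 equiv) in THF–H2O at 0 °C and careful acidification with 1 M HCl should give the vinylogous acid 3-hydroxy-2,4-dimethoxycyclobut-2-en-1-one F5. Mitsunobu O-alkylation of F5 with benzyl alcohol 4 (PPh3, DIAD, THF, 0 °C) then gives 5, where the route is rejoined. The two oxygens of F5 are interchanged by enol tautomerism, so alkylation at either gives the same racemic 5.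

Step 2. The acyloin 2 may lose methanol and rearrange to a semisquarate under trace acid, be oxidised back to 1 by Ag2O, or open under base before it is alkylated. The fallback sets out from 1 and never forms the free carbinol. Ketalisation of 1 with MeOSiMe3 and catalytic TMSOTf in CH2Cl2 at −78 °C → rt gives 2,3,4,4-tetramethoxycyclobut-2-en-1-one F6. Ionic hydrogenation of F6 with Et3SiH and BF3·OEt2 in CH2Cl2 at −78 °C passes through an alkoxy-stabilised cyclobutenyl cation that takes up hydride at either terminus to give the same compound 3, where the route is rejoined.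

**Further compounds**
F1 | step 5 | 1-methoxyvinyllithium | [Li]C(=C)OC
F2 | step 5 | 4-hydroxy-2,3-dimethoxy-4-(1-methoxyethenyl)cyclobut-2-en-1-one (racemic) | COC(=C)C1(O)C(OC)=C(OC)C1=O
F3 | step 5 | 2,3,4-trimethoxy-4-(1-methoxyethenyl)cyclobut-2-en-1-one (racemic) | COC(=C)C1(OC)C(OC)=C(OC)C1=O
F4 | step 5 | 3-(benzyloxy)-2,4-dimethoxy-4-(1-methoxyethenyl)cyclobut-2-en-1-one (racemic) | COC(=C)C1(OC)C(OCc2ccccc2)=C(OC)C1=O
F5 | step 3 | 3-hydroxy-2,4-dimethoxycyclobut-2-en-1-one (racemic) | COC1C(O)=C(OC)C1=O
F6 | step 2 | 2,3,4,4-tetramethoxycyclobut-2-en-1-one | COC1=C(OC)C(OC)(OC)C1=O
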